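**Retrosynthetic overview** (side chain numbered C1 = OCH2, C2 = C=O, C3 = C(=CH2), C4 = CH2, C5 = butenolide carbinol)
1. Target 16 ⇐ allylic alcohol 15 (oxidation) ⇐ alkenyl bromide 7 + aryloxyacetaldehyde 14 (C2–C3, Nozaki–Hiyama–Kishi).
2. Key C–C bond: C4–C5, the bond to the stereogenic carbinol, by intermolecular carbonyl 2-bromoallylation of crotonaldehyde 1 with 2,3-dibromopropene 2; the carbinol is then resolved to (R)-4 by Sharpless kinetic resolution.
3. Butenolide ring: ring-closing metathesis of the methacrylate 6 of (R)-4; the bromoalkene survives as the handle for step 8.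
4. 14 ⇐ hydrangetin 11 (glycidol opening, glycol cleavage); 11 ⇐ 2-methoxyresorcinol 8 + malic acid 9 (Pechmann).
5. Ring order: butenolide (step 4) and coumarin pyranone (step 5) in separate branches; no ring is formed after the coupling.

Assumption: the only stereocentre of the target (butenolide C5) is R as drawn; the carbinol centres of 13 and 15 are made as mixtures because steps 7 and 9 remove them.

**Step 1**
Reactants: 1 (E)-but-2-enal (crotonaldehyde); 2 2,3-dibromoprop-1-ene
Product: 3 rac-(5E)-2-bromohepta-1,5-dien-4-ol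
Conditions: In powder (1.2 equiv), THF/H2O 1:1, rt
Reagents that add atoms: none
Why: Indium-mediated Barbier-type carbonyl allylation: the metal activates only the allylic C–Br bond, and the 2-bromoallyl group adds 1,2 to the enal to make the C4–C5 bond; the carbinol is racemic at this point.

**Step 2**
Reactants: 3
Product: 4 (4R,5E)-2-bromohepta-1,5-dien-4-ol
Conditions: Ti(OiPr)4 (0.15 equiv), L-(+)-diisopropyl tartrate (0.2 equiv), t-BuOOH (0.6 equiv), 4 Å sieves, CH2Cl2, −20 °C, to about 55% conversion
Reagents that add atoms: none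
Why: Sharpless kinetic resolution: with the L-(+)-tartrate the (S)-enantiomer of an (E)-allylic secondary alcohol is epoxidised much faster (as with (E)-cyclohexylpropenylcarbinol), so the unreacted (R)-alcohol is recovered in high ee, which sets the only stereocentre of the target; the electron-poor homoallylic bromoalkene is not epoxidised.

**Step 3**
Reactants: 4; 5 2-methylprop-2-enoyl chloride (methacryloyl chloride)
Product: 6 (4R,5E)-2-bromohepta-1,5-dien-4-yl 2-methylprop-2-enoate
Conditions: Et3N (2 equiv), DMAP (0.1 equiv), CH2Cl2, 0 °C to rt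
Reagents that add atoms: none
Why: DMAP-catalysed O-acylation of a secondary alcohol; the C–O bond of the stereocentre is not touched, so configuration is retained.

**Step 4**
Reactants: 6
Product: 7 (5R)-5-(2-bromoprop-2-en-1-yl)-3-methylfuran-2(5H)-one
Conditions: second-generation Grubbs catalyst (5–10 mol %), toluene (0.01 M), 80 °C
Reagents that add atoms: none
Why: Ring-closing metathesis between the propenyl group and the methacrylate closes the five-membered α-methylbutenolide with loss of propene; the 2-bromoalkene is inert to metathesis, so no cyclopentene or six-membered lactone can form, and the stereocentre is not involved.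

**Step 5**
Reactants: 8 2-methoxybenzene-1,3-diol (2-methoxyresorcinol); 9 DL-malic acid
Product: 11 7-hydroxy-8-methoxy-2H-chromen-2-one (hydrangetin), via 3-oxopropanoic acid 10 (not isolated)
Conditions: conc. H2SO4, 95–100 °C, then ice
Reagents that add atoms: none
Why: von Pechmann condensation: malic acid loses CO and water to formylacetic acid, which substitutes the ring para to one hydroxyl and lactonises onto the other; the phenol is symmetric, so only the 7-hydroxy-8-methoxy isomer can form.

**Step 6**
Reactants: 11; 12 oxiran-2-ylmethanol (glycidol, racemic)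
Product: 13 7-(2,3-dihydroxypropoxy)-8-methoxy-2H-chromen-2-one
Conditions: K2CO3 (0.2 equiv), DMF, 80 °C
Reagents that add atoms: none
Why: Base-catalysed SN2 opening of the epoxide at its terminal carbon by the only phenolic hydroxyl (Williamson-type etherification).

**Step 7**
Reactants: 13
Product: 14 2-[(8-methoxy-2-oxo-2H-chromen-7-yl)oxy]acetaldehyde
Conditions: NaIO4 (1.2 equiv), THF/H2O 2:1, 0 °C to rt; dried by toluene azeotrope and used at once
Reagents that add atoms: none
Why: Malaprade glycol cleavage gives the aryloxyacetaldehyde under neutral conditions that leave the coumarin untouched.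

**Step 8**
Reactants: 7; 14
Product: 15 7-{2-hydroxy-3-methylidene-4-[(2R)-4-methyl-5-oxo-2,5-dihydrofuran-2-yl]butoxy}-8-methoxy-2H-chromen-2-one (both carbinol epimers)
Conditions: CrCl2 (4 equiv), NiCl2 (2 mol %), degassed DMF, rt
Reagents that add atoms: none
Why: Nozaki–Hiyama–Kishi coupling: nickel-catalysed activation of the alkenyl bromide and chromium-mediated addition to the aldehyde only, leaving both lactones alone; no base is present, so C5 cannot epimerise, and the new carbinol centre is uncontrolled because step 9 removes it.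

**Step 9**
Reactants: 15
Product: 16 8-methoxy-7-{3-methylidene-4-[(2R)-4-methyl-5-oxo-2,5-dihydrofuran-2-yl]-2-oxobutoxy}-2H-chromen-2-one (CNP0262059.1)
Conditions: Dess–Martin periodinane (1.3 equiv), CH2Cl2, 0 °C to rt
Reagents that add atoms: none
Why: Dess–Martin oxidation of the secondary allylic alcohol to the α-methylene ketone under near-neutral conditions, so the base-sensitive butenolide centre stays R.

**Compound list**
1 | (E)-but-2-enal (crotonaldehyde) | C/C=C/C=O | starting material
2 | 2,3-dibromoprop-1-ene | C=C(Br)CBr | starting material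
3 | rac-(5E)-2-bromohepta-1,5-dien-4-ol | C/C=C/C(O)CC(Br)=C | intermediate
4 | (4R,5E)-2-bromohepta-1,5-dien-4-ol | C/C=C/[C@H](O)CC(Br)=C | intermediate
5 | 2-methylprop-2-enoyl chloride | CC(=C)C(=O)Cl | starting material
6 | (4R,5E)-2-bromohepta-1,5-dien-4-yl 2-methylprop-2-enoate | C/C=C/[C@H](OC(=O)C(C)=C)CC(Br)=C | intermediate
7 | (5R)-5-(2-bromoprop-2-en-1-yl)-3-methylfuran-2(5H)-one | C=C(Br)C[C@@H]1C=C(C)C(=O)O1 | intermediate
8 | 2-methoxybenzene-1,3-diol | COc1c(O)cccc1O | starting material
9 | DL-malic acid | OC(CC(=O)O)C(=O)O | starting material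
10 | 3-oxopropanoic acid (formylacetic acid) | O=CCC(=O)O | intermediate (not isolated)
11 | 7-hydroxy-8-methoxy-2H-chromen-2-one (hydrangetin) | COc1c(O)ccc2ccc(=O)oc12 | intermediate
12 | oxiran-2-ylmethanol (glycidol, racemic) | OCC1CO1 | starting material
13 | 7-(2,3-dihydroxypropoxy)-8-methoxy-2H-chromen-2-one | COc1c(OCC(O)CO)ccc2ccc(=O)oc12 | intermediate
14 | 2-[(8-methoxy-2-oxo-2H-chromen-7-yl)oxy]acetaldehyde | COc1c(OCC=O)ccc2ccc(=O)oc12 | intermediate
15 | 7-{2-hydroxy-3-methylidene-4-[(2R)-4-methyl-5-oxo-2,5-dihydrofuran-2-yl]butoxy}-8-methoxy-2H-chromen-2-one | C=C(C[C@@H]1C=C(C)C(=O)O1)C(O)COc1ccc2ccc(=O)oc2c1OC | intermediate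
16 | 8-methoxy-7-{3-methylidene-4-[(2R)-4-methyl-5-oxo-2,5-dihydrofuran-2-yl]-2-oxobutoxy}-2H-chromen-2-one | C=C(C[C@@H]1C=C(C)C(=O)O1)C(=O)COc1ccc2ccc(=O)oc2c1OC | target

**Totals**
Total steps: 9. Longest linear sequence: 6 steps (steps 1, 2, 3, 4, 8, 9; the coumarin branch is steps 5, 6, 7, 8, 9).

**Three steps most likely to fail**

Step 8 (alkenyl bromides are the slowest partners in this coupling and aldehyde 14 is fragile). The fallback sets out from 7 and 11 and comes back at 16. Bromide 7 is stannylated (Me3SnSnMe3, Pd(PPh3)4, toluene, 80 °C) to (5R)-3-methyl-5-[2-(trimethylstannyl)prop-2-en-1-yl]furan-2(5H)-one F1. Phenol 11 is alkylated with tert-butyl bromoacetate (K2CO3, acetone) to tert-butyl 2-[(8-methoxy-2-oxo-2H-chromen-7-yl)oxy]acetate F2. This is cleaved with CF3CO2H to 2-[(8-methoxy-2-oxo-2H-chromen-7-yl)oxy]acetic acid F3 and converted with oxalyl chloride and catalytic DMF into 2-[(8-methoxy-2-oxo-2H-chromen-7-yl)oxy]acetyl chloride F4. Stille acylation of F1 with F4 (Pd2(dba)3, tri(2-furyl)phosphine, THF, 50 °C) gives enone 16 directly, so step 9 is not needed on this path.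

Step 4 (a trisubstituted butenolide alkene has to form next to a bromoalkene that may shorten catalyst life). The fallback sets out from 4 and comes back at 7. Alcohol 4 is esterified with 2-(diethoxyphosphoryl)propanoic acid (DCC, DMAP, CH2Cl2) to (4R,5E)-2-bromohepta-1,5-dien-4-yl 2-(diethoxyphosphoryl)propanoate F5. Only the propenyl double bond is cleaved (OsO4 cat., NaIO4, 2,6-lutidine, dioxane/H2O; the electron-poor bromoalkene reacts far more slowly) to (2R)-4-bromo-1-oxopent-4-en-2-yl 2-(diethoxyphosphoryl)propanoate F6. Intramolecular Horner–Wadsworth–Emmons ring closure under Masamune–Roush conditions (LiCl, iPr2NEt, MeCN, 0 °C) then gives 7; its ee must be checked because the α-acyloxy aldehyde can epimerise.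

Step 5 (hot H2SO4 can sulfonate or demethylate the electron-rich ring, and Pechmann yields with malic acid are modest). The fallback sets out from 8 and comes back at 11. Vilsmeier–Haack formylation (POCl3, DMF, MeCN, 0 °C to rt, then water) gives 2,4-dihydroxy-3-methoxybenzaldehyde F7. Wittig reaction with ethyl (triphenylphosphoranylidene)acetate in refluxing N,N-diethylaniline gives ethyl (2E)-3-(2,4-dihydroxy-3-methoxyphenyl)prop-2-enoate F8, which isomerises and lactonises in the same pot to 11.

**Further compounds**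
F1 | step 8 | (5R)-3-methyl-5-[2-(trimethylstannyl)prop-2-en-1-yl]furan-2(5H)-one | C=C(C[C@@H]1C=C(C)C(=O)O1)[Sn](C)(C)C
F2 | step 8 | tert-butyl 2-[(8-methoxy-2-oxo-2H-chromen-7-yl)oxy]acetate | COc1c(OCC(=O)OC(C)(C)C)ccc2ccc(=O)oc12
F3 | step 8 | 2-[(8-methoxy-2-oxo-2H-chromen-7-yl)oxy]acetic acid | COc1c(OCC(=O)O)ccc2ccc(=O)oc12
F4 | step 8 | 2-[(8-methoxy-2-oxo-2H-chromen-7-yl)oxy]acetyl chloride | COc1c(OCC(=O)Cl)ccc2ccc(=O)oc12
F5 | step 4 | (4R,5E)-2-bromohepta-1,5-dien-4-yl 2-(diethoxyphosphoryl)propanoate | C/C=C/[C@H](OC(=O)C(C)P(=O)(OCC)OCC)CC(Br)=C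
F6 | step 4 | (2R)-4-bromo-1-oxopent-4-en-2-yl 2-(diethoxyphosphoryl)propanoate | O=C[C@H](OC(=O)C(C)P(=O)(OCC)OCC)CC(Br)=C
F7 | step 5 | 2,4-dihydroxy-3-methoxybenzaldehyde | COc1c(O)ccc(C=O)c1O
F8 | step 5 | ethyl (2E)-3-(2,4-dihydroxy-3-methoxyphenyl)prop-2-enoate | CCOC(=O)/C=C/c1ccc(O)c(OC)c1O
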